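**Strategy.** Everything rests on disconnecting the C9–C10 single bond between the C2–C9 tetraenoate and the C10=C11 chloroalkene. The key step exploits that the (10Z)-C11(Cl)=C10H unit is the syn adduct of chlorine and C9 across a terminal alkyne C10≡C11: in one flask, BCl3 chloroboration of the silylated C10–C23 alkynyl polyol, boronate formation and Suzuki–Miyaura coupling with the C9 vinyl iodide of the C1–C9 tetraenoate (already esterified to O3 of the (1S,3R,4S)-cyclohexane ring, from (S)-cyclohex-3-enecarboxylic acid) create the C9–C10 bond, the C11–Cl bond and the 10Z geometry. The precursor therefore is a plain terminal alkyne that carries no vinyl chloride.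

Key step: step 27

Conventions and assumptions: chain locants C1–C23 count from the ester carbonyl of the target; TBS = tert-butyldimethylsilyl, TES = triethylsilyl, PMB = 4-methoxybenzyl; compounds 1, 3, 4, 6, 17, 20, 27 and 37 are taken as commercial; in step 11 the catalyst enantiomer is the one that delivers the (R)-chloride.

**Step 1**
Reactants: 1 triethyl (E)-4-phosphonocrotonate
Product: 2 (2E)-4-(diethoxyphosphoryl)but-2-enoic acid
Conditions: LiOH·H2O, THF/H2O, 0 °C → rt; then 1 M HCl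
Reagents that add atoms: lithium hydroxide, [Li+].[OH-]
Why: Saponification, in which hydroxide attacks only the carboxylic ethyl ester because the diethyl phosphonate is far less electrophilic, and the E olefin is retained.

**Step 2**
Reactants: 3 2,2-dimethoxyacetaldehyde; 4 2-(triphenylphosphoranylidene)propanal
Product: 5 (2E)-4,4-dimethoxy-2-methylbut-2-enal
Conditions: CH2Cl2, rt (3 in slight excess)
Reagents that add atoms: none
Why: Wittig olefination with a stabilised α-branched formyl ylide is E-selective, and the trisubstituted enal formed is less electrophilic than 3, so mono-olefination should dominate.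

**Step 3**
Reactants: 6 (1S)-cyclohex-3-ene-1-carboxylic acid
Product: 7 (1S,4S,5S)-4-iodo-6-oxabicyclo[3.2.1]octan-7-one
Conditions: I2, KI, NaHCO3, H2O/CH2Cl2, 0 °C → rt, dark
Reagents that add atoms: iodine, II
Why: Iodolactonisation, in which the carboxylate opens the iodonium ion anti in a 5-exo mode, so the C1 centre fixes the C3–O bond cis to C1 and the C4–I bond trans to it.

**Step 4**
Reactants: 7 iodolactone
Product: 8 allyl (1S,3S,6R)-7-oxabicyclo[4.1.0]heptane-3-carboxylate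
Conditions: allyl alcohol (solvent), K2CO3, rt
Reagents that add atoms: allyl alcohol, C=CCO
Why: Transesterification by allyl alkoxide opens the lactone and the freed C3 alkoxide displaces the antiperiplanar C4 iodide (intramolecular Williamson SN2, inversion at C4), giving the epoxide syn to the ester.

**Step 5**
Reactants: 8 epoxy ester; 2 phosphonocrotonic acid
Product: 9 allyl (1S,3R,4R)-3-{[(2E)-4-(diethoxyphosphoryl)but-2-enoyl]oxy}-4-hydroxycyclohexane-1-carboxylate
Conditions: 2 (2 equiv), Cs2CO3 (20 mol%), DMF, 70 °C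
Reagents that add atoms: none
Why: SN2 epoxide opening by the caesium carboxylate should follow the Fürst–Plattner (trans-diaxial) rule through the half-chair with an equatorial ester, so attack occurs at C3 with inversion (3R) and the C4 hydroxyl stays cis to the ester.

**Step 6**
Reactants: 9 trans-hydroxy ester
Product: 12 allyl (1S,3R,4S)-3-{[(2E)-4-(diethoxyphosphoryl)but-2-enoyl]oxy}-4-hydroxycyclohexane-1-carboxylate, via C4 triflate 10 (not isolated), via acyloxonium triflate 11 (not isolated)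
Conditions: Tf2O, pyridine, CH2Cl2, −30 → 0 °C; then H2O/THF, rt
Reagents that add atoms: water, O
Why: Triflation is followed by neighbouring-group participation of the antiperiplanar C3 acyloxy group (SN2 inversion at C4 to a cis-fused 1,3-dioxolan-2-ylium ion), and water should open the ortho-acid with stereoelectronically preferred retention of the axial C3 ester, giving the cis-3-acyloxy-4-ol (4S).

**Step 7**
Reactants: 12 cis-hydroxy ester
Product: 13 allyl (1S,3R,4S)-4-(TBS-oxy)-3-{[(2E)-4-(diethoxyphosphoryl)but-2-enoyl]oxy}cyclohexane-1-carboxylate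
Conditions: TBSOTf, 2,6-lutidine, CH2Cl2, −78 → 0 °C
Reagents that add atoms: tert-butyldimethylsilyl triflate, CC(C)(C)[Si](C)(C)OS(=O)(=O)C(F)(F)F
Why: Silylation of the secondary alcohol with a silyl triflate and a hindered pyridine base is fast at low temperature and should outrun acyl migration.

**Step 8**
Reactants: 13 phosphonate; 5 acetal enal
Product: 15 allyl (1S,3R,4S)-4-(TBS-oxy)-3-{[(2E,4E,6E)-6-methyl-8-oxoocta-2,4,6-trienoyl]oxy}cyclohexane-1-carboxylate, via dimethyl acetal 14 (not isolated)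
Conditions: LiHMDS, THF, −78 °C; 5, −78 → 0 °C; then 1 M aq HCl, THF, 0 °C
Reagents that add atoms: water, O
Why: Vinylogous Horner–Wadsworth–Emmons olefination at the γ-carbon of the phosphonocrotonate should give the new C4=C5 bond E, and the conjugated dimethyl acetal is hydrolysed by dilute acid in the work-up.

**Step 9**
Reactants: 15 trienal
Product: 16 allyl (1S,3R,4S)-4-(TBS-oxy)-3-{[(2E,4E,6E,8E)-9-iodo-6-methylnona-2,4,6,8-tetraenoyl]oxy}cyclohexane-1-carboxylate
Conditions: CrCl2, CHI3, THF/dioxane (1:6), 0 °C → rt, dark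
Reagents that add atoms: iodoform, IC(I)I
Why: Takai iodo-olefination, in which the geminal dichromium species adds to the aldehyde and eliminates to the (E)-vinyl iodide while the esters stay untouched.

**Step 10**
Reactants: 17 but-1-yne
Product: 19 (1E)-1-iodobut-1-ene, via alkenylzirconocene 18 (not isolated)
Conditions: Cp2Zr(H)Cl, CH2Cl2, rt; then I2, 0 °C
Reagents that add atoms: iodine, II
Why: Hydrozirconation with the Schwartz reagent is a syn anti-Markovnikov addition and iodinolysis of the C–Zr bond proceeds with retention, giving the E iodide.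

**Step 11**
Reactants: 20 3-(PMB-oxy)propanal
Product: 21 (2R)-2-chloro-3-(PMB-oxy)propanal
Conditions: NCS, trans-2,5-diphenylpyrrolidine (10 mol%, enantiomer giving 2R), CH2Cl2, 0 °C → rt; pentane, filter; used at once
Reagents that add atoms: N-chlorosuccinimide, O=C1CCC(=O)N1Cl
Why: Enamine-catalysed electrophilic α-chlorination, in which the C2-symmetric pyrrolidine shields one enamine face so that chlorine is delivered to the other and sets C18.

**Step 12**
Reactants: 21 α-chloroaldehyde; 19 (1E)-1-iodobut-1-ene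
Product: 23 (2R,3S,4E)-2-chloro-1-(PMB-oxy)hept-4-en-3-ol, via alkenyllithium 22 (not isolated)
Conditions: 19, t-BuLi (2 equiv per iodide), Et2O, −78 °C; then 21, −78 °C; sat. aq NH4Cl at −78 °C
Reagents that add atoms: none
Why: Iodine–lithium exchange with retention gives the alkenyllithium, whose 1,2-addition to the α-chloroaldehyde should follow the Cornforth (polar Felkin–Anh) model and give the 18,19-anti chlorohydrin (C19 S).

**Step 13**
Reactants: 23 chlorohydrin
Product: 24 (2R,3S,4E)-3-(TBS-oxy)-2-chloro-1-(PMB-oxy)hept-4-ene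
Conditions: TBSOTf, 2,6-lutidine, CH2Cl2, −78 → 0 °C
Reagents that add atoms: tert-butyldimethylsilyl triflate, CC(C)(C)[Si](C)(C)OS(=O)(=O)C(F)(F)F
Why: Silyl ether formation with a non-nucleophilic base, which protects C19–OH without closing the chlorohydrin to an epoxide.

**Step 14**
Reactants: 24 PMB ether
Product: 25 (2R,3S,4E)-3-(TBS-oxy)-2-chlorohept-4-en-1-ol
Conditions: DDQ, CH2Cl2/pH 7 buffer, 0 °C
Reagents that add atoms: none
Why: Oxidative PMB cleavage by DDQ (benzylic oxocarbenium ion, hydrolysed by the buffer) leaves the silyl ether, the alkene and the chloride untouched.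

**Step 15**
Reactants: 25 primary alcohol
Product: 26 (2S,3S,4E)-3-(TBS-oxy)-2-chlorohept-4-enal
Conditions: Dess–Martin periodinane, NaHCO3, CH2Cl2, 0 °C → rt; used crude
Reagents that add atoms: none
Why: Dess–Martin oxidation under buffered non-basic conditions should give the configurationally labile α-chloroaldehyde without epimerisation or β-elimination.

**Step 16**
Reactants: 27 methyl (4R)-2,2-dimethyl-1,3-dioxolane-4-carboxylate
Product: 28 (4R)-N-methoxy-N,2,2-trimethyl-1,3-dioxolane-4-carboxamide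
Conditions: MeNHOMe·HCl, i-PrMgCl, THF, −20 °C
Reagents that add atoms: N,O-dimethylhydroxylamine hydrochloride, CNOC.Cl
Why: Weinreb amide formation, in which the chloromagnesium amide acylates on the ester at low temperature without touching the α-stereocentre.

**Step 17**
Reactants: 28 Weinreb amide
Product: 29 1-[(4R)-2,2-dimethyl-1,3-dioxolan-4-yl]ethan-1-one
Conditions: MeMgBr, THF, 0 °C; aq NH4Cl
Reagents that add atoms: methylmagnesium bromide, C[Mg]Br
Why: Grignard addition to a Weinreb amide stops at the chelated tetrahedral intermediate, which releases the methyl ketone only on work-up.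

**Step 18**
Reactants: 29 methyl ketone; 26 α-chloroaldehyde
Product: 31 (3R,4R,5S,6E)-5-(TBS-oxy)-4-chloro-1-[(4R)-2,2-dimethyl-1,3-dioxolan-4-yl]-3-hydroxynon-6-en-1-one, via lithium enolate 30 (not isolated)
Conditions: LDA, THF, −78 °C; then 26, −78 °C; aq NH4Cl at −78 °C
Reagents that add atoms: none
Why: Kinetic deprotonation at the methyl group gives the lithium enolate, and its aldol addition to the α-chloroaldehyde should be governed by the Cornforth model (helped by the anti α-chloro/β-silyloxy arrangement), giving the 17,18-anti adduct (C17 R).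

**Step 19**
Reactants: 31 β-hydroxy ketone
Product: 32 (1S,3R,4R,5S,6E)-5-(TBS-oxy)-4-chloro-1-[(4R)-2,2-dimethyl-1,3-dioxolan-4-yl]non-6-ene-1,3-diol
Conditions: Et2BOMe, THF/MeOH (4:1), −78 °C; NaBH4, −78 °C; AcOH, MeOH co-evaporation
Reagents that add atoms: none
Why: Narasaka–Prasad reduction, in which the diethylboron chelate is reduced by external axial hydride to the 1,3-syn diol (C15 S).

**Step 20**
Reactants: 32 acetonide diol
Product: 33 (2R,3S,5R,6R,7S,8E)-7-(TBS-oxy)-6-chloroundec-8-ene-1,2,3,5-tetrol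
Conditions: PPTS (cat.), MeOH, rt
Reagents that add atoms: none
Why: Acid-catalysed transketalisation to the large excess of methanol removes the terminal isopropylidene acetal while the secondary TBS ether and the chlorohydrin should survive.

**Step 21**
Reactants: 33 tetrol
Product: 35 (2R,3S,5R,6R,7S,8E)-2,3,5,7-tetrakis(TBS-oxy)-6-chloro-1-(TES-oxy)undec-8-ene, via primary TES ether 34 (not isolated)
Conditions: TESCl (1.05 equiv), imidazole, CH2Cl2, −40 °C; then 2,6-lutidine, TBSOTf (excess), −40 → 0 °C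
Reagents that add atoms: chlorotriethylsilane, CC[Si](Cl)(CC)CC; tert-butyldimethylsilyl triflate, CC(C)(C)[Si](C)(C)OS(=O)(=O)C(F)(F)F
Why: Silyl ether formation, in which the small TES chloride reacts selectively at the primary hydroxyl at low temperature and the silyl triflate then caps the three secondary hydroxyls in the same flask.

**Step 22**
Reactants: 35 TES/TBS ether
Product: 36 (2S,3S,5R,6R,7S,8E)-2,3,5,7-tetrakis(TBS-oxy)-6-chloroundec-8-enal
Conditions: (COCl)2, DMSO, CH2Cl2, −78 → −30 °C; Et3N, −78 → 0 °C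
Reagents that add atoms: none
Why: Under Swern conditions a primary TES ether is cleaved by the chlorosulfonium ion and oxidised directly to the aldehyde, while secondary TBS ethers are inert.

**Step 23**
Reactants: 37 but-3-yn-2-ol (single enantiomer, chosen for step 25)
Product: 38 but-3-yn-2-yl methanesulfonate
Conditions: MsCl, Et3N, CH2Cl2, −78 → 0 °C
Reagents that add atoms: methanesulfonyl chloride, CS(=O)(=O)Cl
Why: Sulfonylation at oxygen proceeds with retention at the carbinol carbon.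

**Step 24**
Reactants: 38 propargylic mesylate
Product: 39 tributyl(buta-1,2-dien-1-yl)stannane
Conditions: Bu3SnH, LDA, THF, 0 °C; CuBr·SMe2, −78 °C; then 38, −78 °C
Reagents that add atoms: tributyltin hydride, CCCC[SnH](CCCC)CCCC
Why: Anti SN2′ displacement of the propargylic mesylate by the stannylcuprate transfers central to axial chirality and should give the enantioenriched allene.

**Step 25**
Reactants: 36 α-silyloxy aldehyde; 39 allenylstannane (enantiomer chosen for the (3S,4R)-alcohol)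
Product: 40 (3S,4R,5R,6S,8R,9R,10S,11E)-5,6,8,10-tetrakis(TBS-oxy)-9-chloro-3-methyltetradec-11-en-1-yn-4-ol
Conditions: BF3·OEt2, CH2Cl2, −78 °C
Reagents that add atoms: none
Why: BF3-promoted anti SE2′ propargylation (Marshall-type) through an open antiperiplanar transition state gives the 12,13-syn adduct with C12 fixed by the allene axis, and this facial preference matches Felkin–Anh addition anti to the C14 silyloxy group (13,14-anti).

**Step 26**
Reactants: 40 homopropargylic alcohol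
Product: 41 (3S,4R,5S,6S,8R,9R,10S,11E)-4,5,6,8,10-pentakis(TBS-oxy)-9-chloro-3-methyltetradec-11-en-1-yne
Conditions: TBSOTf, 2,6-lutidine, CH2Cl2, 0 °C → rt
Reagents that add atoms: tert-butyldimethylsilyl triflate, CC(C)(C)[Si](C)(C)OS(=O)(=O)C(F)(F)F
Why: Silyl triflate with a hindered base silylates even the congested C13 hydroxyl, so that no Lewis-basic OH remains for the key step.

**Step 27**
Reactants: 41 C10–C23 alkyne; 16 C1–C9 iodotetraenoate
Product: 44 allyl (1S,3R,4S)-4-(TBS-oxy)-3-{[(2E,4E,6E,8E,10Z,12R,13R,14S,15S,17R,18R,19S,20E)-11,18-dichloro-13,14,15,17,19-pentakis(TBS-oxy)-6,12-dimethyltricosa-2,4,6,8,10,20-hexaenoyl]oxy}cyclohexane-1-carboxylate, via alkenyldichloroborane 42 (not isolated), via pinacol boronate 43 (not isolated)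
Conditions: BCl3 (1.05 equiv), CH2Cl2, −78 °C; Et3N then pinacol, −78 °C → rt; evaporate; 16, Pd(PPh3)4 (10 mol%), TlOEt, THF/H2O (3:1), rt, dark
Reagents that add atoms: boron trichloride, ClB(Cl)Cl
Why: BCl3 adds across the terminal alkyne C10≡C11 in a Markovnikov syn-1,2-chloroboration (Cl to internal C11, BCl2 to C10), so chlorine and boron are cis and the C10=C11 geometry is fixed before any C–C bond forms; Et3N/pinacol then trap dichloroborane 42 as boronate 43. Oxidative addition of Pd(0) into the C9–I bond of 16, TlOEt-accelerated transmetallation of 43 and reductive elimination form C9–C10 with retention at both alkenes, so C9 ends cis to chlorine (10Z) and 8E is kept. The closest known reaction types are alkyne haloboration followed by Pd cross-coupling and thallium-accelerated Suzuki–Miyaura polyene couplings. No ring is closed and no stereocentre is created; the only new stereo-element is the C10=C11 geometry, controlled by the syn addition. The step needs Cl delivery to C11 (secured by the terminal alkyne), survival of the silyl ethers towards BCl3 (all hydroxyls as TBS ethers, one equivalent at −78 °C, amine quench before warming) and C–I over C–Cl oxidative addition (vinyl iodide against vinyl and alkyl chloride at room temperature with PPh3 ligands).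

**Step 28**
Reactants: 44 allyl ester
Product: 45 (1S,3R,4S)-4-(TBS-oxy)-3-{[(2E,4E,6E,8E,10Z,12R,13R,14S,15S,17R,18R,19S,20E)-11,18-dichloro-13,14,15,17,19-pentakis(TBS-oxy)-6,12-dimethyltricosa-2,4,6,8,10,20-hexaenoyl]oxy}cyclohexane-1-carboxylic acid
Conditions: Pd(PPh3)4 (10 mol%), morpholine, THF, rt, dark
Reagents that add atoms: none
Why: Tsuji–Trost deallylation, in which Pd(0) ionises the allyl ester to a π-allyl complex that morpholine captures, a neutral process that should leave the dienoate ester, the silyl ethers and the vinyl chloride intact.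

**Step 29**
Reactants: 45 hexasilylated acid
Product: 46 CNP0353301.1, (1S,3R,4S)-3-{[(2E,4E,6E,8E,10Z,12R,13R,14S,15S,17R,18R,19S,20E)-11,18-dichloro-13,14,15,17,19-pentahydroxy-6,12-dimethyltricosa-2,4,6,8,10,20-hexaenoyl]oxy}-4-hydroxycyclohexane-1-carboxylic acid
Conditions: HF·pyridine, pyridine, THF, 0 °C → rt, dark
Reagents that add atoms: none
Why: Fluoride-mediated desilylation under buffered, mildly acidic conditions should remove all six TBS groups without closing the chlorohydrin to an epoxide or migrating the dienoate ester.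

**Compound list**

1 | triethyl (E)-4-phosphonocrotonate | CCOC(=O)/C=C/CP(=O)(OCC)OCC | starting material
2 | (2E)-4-(diethoxyphosphoryl)but-2-enoic acid | OC(=O)/C=C/CP(=O)(OCC)OCC | intermediate
3 | 2,2-dimethoxyacetaldehyde | COC(OC)C=O | starting material
4 | 2-(triphenylphosphoranylidene)propanal | CC(C=O)=P(c1ccccc1)(c1ccccc1)c1ccccc1 | starting material
5 | (2E)-4,4-dimethoxy-2-methylbut-2-enal | COC(OC)/C=C(\C)C=O | intermediate
6 | (1S)-cyclohex-3-ene-1-carboxylic acid | OC(=O)[C@@H]1CC=CCC1 | starting material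
7 | (1S,4S,5S)-4-iodo-6-oxabicyclo[3.2.1]octan-7-one | O=C1O[C@H]2C[C@@H]1CC[C@@H]2I | intermediate
8 | allyl (1S,3S,6R)-7-oxabicyclo[4.1.0]heptane-3-carboxylate | O1[C@H]2C[C@@H](C(=O)OCC=C)CC[C@@H]12 | intermediate
9 | allyl (1S,3R,4R)-3-{[(2E)-4-(diethoxyphosphoryl)but-2-enoyl]oxy}-4-hydroxycyclohexane-1-carboxylate | CCOP(=O)(OCC)C/C=C/C(=O)O[C@@H]1C[C@@H](C(=O)OCC=C)CC[C@H]1O | intermediate
10 | C4 triflate of 9 (1S,3R,4R) | CCOP(=O)(OCC)C/C=C/C(=O)O[C@@H]1C[C@@H](C(=O)OCC=C)CC[C@H]1OS(=O)(=O)C(F)(F)F | intermediate (not isolated)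
11 | cis-fused 1,3-dioxolan-2-ylium triflate bridging O3 and O4 on the ring face anti to the allyl ester, 2-substituent (1E)-3-(diethoxyphosphoryl)prop-1-enyl | CCOP(=O)(OCC)C/C=C/C1=[O+][C@H]2CC[C@H](C(=O)OCC=C)C[C@H]2O1.[O-]S(=O)(=O)C(F)(F)F | intermediate (not isolated)
12 | allyl (1S,3R,4S)-3-{[(2E)-4-(diethoxyphosphoryl)but-2-enoyl]oxy}-4-hydroxycyclohexane-1-carboxylate | CCOP(=O)(OCC)C/C=C/C(=O)O[C@@H]1C[C@@H](C(=O)OCC=C)CC[C@@H]1O | intermediate
13 | allyl (1S,3R,4S)-4-(TBS-oxy)-3-{[(2E)-4-(diethoxyphosphoryl)but-2-enoyl]oxy}cyclohexane-1-carboxylate | CCOP(=O)(OCC)C/C=C/C(=O)O[C@@H]1C[C@@H](C(=O)OCC=C)CC[C@@H]1O[Si](C)(C)C(C)(C)C | intermediate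
14 | allyl (1S,3R,4S)-4-(TBS-oxy)-3-{[(2E,4E,6E)-8,8-dimethoxy-6-methylocta-2,4,6-trienoyl]oxy}cyclohexane-1-carboxylate | COC(OC)/C=C(C)/C=C/C=C/C(=O)O[C@@H]1C[C@@H](C(=O)OCC=C)CC[C@@H]1O[Si](C)(C)C(C)(C)C | intermediate (not isolated)
15 | allyl (1S,3R,4S)-4-(TBS-oxy)-3-{[(2E,4E,6E)-6-methyl-8-oxoocta-2,4,6-trienoyl]oxy}cyclohexane-1-carboxylate | O=C/C=C(C)/C=C/C=C/C(=O)O[C@@H]1C[C@@H](C(=O)OCC=C)CC[C@@H]1O[Si](C)(C)C(C)(C)C | intermediate
16 | allyl (1S,3R,4S)-4-(TBS-oxy)-3-{[(2E,4E,6E,8E)-9-iodo-6-methylnona-2,4,6,8-tetraenoyl]oxy}cyclohexane-1-carboxylate | I/C=C/C=C(C)/C=C/C=C/C(=O)O[C@@H]1C[C@@H](C(=O)OCC=C)CC[C@@H]1O[Si](C)(C)C(C)(C)C | intermediate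
17 | but-1-yne | CCC#C | starting material
18 | [(1E)-but-1-enyl]chloridobis(cyclopentadienyl)zirconium | CC/C=C/[Zr](Cl)(C1C=CC=C1)C1C=CC=C1 | intermediate (not isolated)
19 | (1E)-1-iodobut-1-ene | CC/C=C/I | intermediate
20 | 3-[(4-methoxybenzyl)oxy]propanal | COc1ccc(COCCC=O)cc1 | starting material
21 | (2R)-2-chloro-3-[(4-methoxybenzyl)oxy]propanal | O=C[C@H](Cl)COCc1ccc(OC)cc1 | intermediate
22 | (1E)-but-1-enyllithium | CC/C=C/[Li] | intermediate (not isolated)
23 | (2R,3S,4E)-2-chloro-1-[(4-methoxybenzyl)oxy]hept-4-en-3-ol | CC/C=C/[C@H](O)[C@H](Cl)COCc1ccc(OC)cc1 | intermediate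
24 | (2R,3S,4E)-3-(TBS-oxy)-2-chloro-1-[(4-methoxybenzyl)oxy]hept-4-ene | CC/C=C/[C@H](O[Si](C)(C)C(C)(C)C)[C@H](Cl)COCc1ccc(OC)cc1 | intermediate
25 | (2R,3S,4E)-3-(TBS-oxy)-2-chlorohept-4-en-1-ol | CC/C=C/[C@H](O[Si](C)(C)C(C)(C)C)[C@H](Cl)CO | intermediate
26 | (2S,3S,4E)-3-(TBS-oxy)-2-chlorohept-4-enal | CC/C=C/[C@H](O[Si](C)(C)C(C)(C)C)[C@H](Cl)C=O | intermediate
27 | methyl (4R)-2,2-dimethyl-1,3-dioxolane-4-carboxylate | COC(=O)[C@@H]1OC(C)(C)OC1 | starting material
28 | (4R)-N-methoxy-N,2,2-trimethyl-1,3-dioxolane-4-carboxamide | CON(C)C(=O)[C@@H]1OC(C)(C)OC1 | intermediate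
29 | 1-[(4R)-2,2-dimethyl-1,3-dioxolan-4-yl]ethan-1-one | CC(=O)[C@@H]1OC(C)(C)OC1 | intermediate
30 | lithium enolate of 29 (methyl side) | C=C(O[Li])[C@@H]1OC(C)(C)OC1 | intermediate (not isolated)
31 | (3R,4R,5S,6E)-5-(TBS-oxy)-4-chloro-1-[(4R)-2,2-dimethyl-1,3-dioxolan-4-yl]-3-hydroxynon-6-en-1-one | CC/C=C/[C@H](O[Si](C)(C)C(C)(C)C)[C@H](Cl)[C@H](O)CC(=O)[C@@H]1OC(C)(C)OC1 | intermediate
32 | (1S,3R,4R,5S,6E)-5-(TBS-oxy)-4-chloro-1-[(4R)-2,2-dimethyl-1,3-dioxolan-4-yl]non-6-ene-1,3-diol | CC/C=C/[C@H](O[Si](C)(C)C(C)(C)C)[C@H](Cl)[C@H](O)C[C@H](O)[C@@H]1OC(C)(C)OC1 | intermediate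
33 | (2R,3S,5R,6R,7S,8E)-7-(TBS-oxy)-6-chloroundec-8-ene-1,2,3,5-tetrol | CC/C=C/[C@H](O[Si](C)(C)C(C)(C)C)[C@H](Cl)[C@H](O)C[C@H](O)[C@H](O)CO | intermediate
34 | (2R,3S,5R,6R,7S,8E)-7-(TBS-oxy)-6-chloro-1-(TES-oxy)undec-8-ene-2,3,5-triol | CC/C=C/[C@H](O[Si](C)(C)C(C)(C)C)[C@H](Cl)[C@H](O)C[C@H](O)[C@H](O)CO[Si](CC)(CC)CC | intermediate (not isolated)
35 | (2R,3S,5R,6R,7S,8E)-2,3,5,7-tetrakis(TBS-oxy)-6-chloro-1-(TES-oxy)undec-8-ene | CC/C=C/[C@H](O[Si](C)(C)C(C)(C)C)[C@H](Cl)[C@H](O[Si](C)(C)C(C)(C)C)C[C@H](O[Si](C)(C)C(C)(C)C)[C@H](O[Si](C)(C)C(C)(C)C)CO[Si](CC)(CC)CC | intermediate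
36 | (2S,3S,5R,6R,7S,8E)-2,3,5,7-tetrakis(TBS-oxy)-6-chloroundec-8-enal | CC/C=C/[C@H](O[Si](C)(C)C(C)(C)C)[C@H](Cl)[C@H](O[Si](C)(C)C(C)(C)C)C[C@H](O[Si](C)(C)C(C)(C)C)[C@H](O[Si](C)(C)C(C)(C)C)C=O | intermediate
37 | but-3-yn-2-ol (the appropriate enantiomer for step 25; stereochemistry of 37–39 not shown) | CC(O)C#C | starting material
38 | but-3-yn-2-yl methanesulfonate | CC(OS(C)(=O)=O)C#C | intermediate
39 | tributyl(buta-1,2-dien-1-yl)stannane | CC([H])=C=C([H])[Sn](CCCC)(CCCC)CCCC | intermediate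
40 | (3S,4R,5R,6S,8R,9R,10S,11E)-5,6,8,10-tetrakis(TBS-oxy)-9-chloro-3-methyltetradec-11-en-1-yn-4-ol | CC/C=C/[C@H](O[Si](C)(C)C(C)(C)C)[C@H](Cl)[C@H](O[Si](C)(C)C(C)(C)C)C[C@H](O[Si](C)(C)C(C)(C)C)[C@H](O[Si](C)(C)C(C)(C)C)[C@H](O)[C@@H](C)C#C | intermediate
41 | (3S,4R,5S,6S,8R,9R,10S,11E)-4,5,6,8,10-pentakis(TBS-oxy)-9-chloro-3-methyltetradec-11-en-1-yne | CC/C=C/[C@H](O[Si](C)(C)C(C)(C)C)[C@H](Cl)[C@H](O[Si](C)(C)C(C)(C)C)C[C@H](O[Si](C)(C)C(C)(C)C)[C@H](O[Si](C)(C)C(C)(C)C)[C@H](O[Si](C)(C)C(C)(C)C)[C@@H](C)C#C | intermediate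
42 | dichloro[(1Z,3R,4R,5S,6S,8R,9R,10S,11E)-2,9-dichloro-4,5,6,8,10-pentakis(TBS-oxy)-3-methyltetradeca-1,11-dien-1-yl]borane | CC/C=C/[C@H](O[Si](C)(C)C(C)(C)C)[C@H](Cl)[C@H](O[Si](C)(C)C(C)(C)C)C[C@H](O[Si](C)(C)C(C)(C)C)[C@H](O[Si](C)(C)C(C)(C)C)[C@H](O[Si](C)(C)C(C)(C)C)[C@@H](C)/C(Cl)=C/B(Cl)Cl | intermediate (not isolated)
43 | 2-[(1Z,3R,4R,5S,6S,8R,9R,10S,11E)-2,9-dichloro-4,5,6,8,10-pentakis(TBS-oxy)-3-methyltetradeca-1,11-dien-1-yl]-4,4,5,5-tetramethyl-1,3,2-dioxaborolane | CC/C=C/[C@H](O[Si](C)(C)C(C)(C)C)[C@H](Cl)[C@H](O[Si](C)(C)C(C)(C)C)C[C@H](O[Si](C)(C)C(C)(C)C)[C@H](O[Si](C)(C)C(C)(C)C)[C@H](O[Si](C)(C)C(C)(C)C)[C@@H](C)/C(Cl)=C/B1OC(C)(C)C(C)(C)O1 | intermediate (not isolated)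
44 | allyl ester, hexakis-TBS ether of the target (name as in step 27) | CC/C=C/[C@H](O[Si](C)(C)C(C)(C)C)[C@H](Cl)[C@H](O[Si](C)(C)C(C)(C)C)C[C@H](O[Si](C)(C)C(C)(C)C)[C@H](O[Si](C)(C)C(C)(C)C)[C@H](O[Si](C)(C)C(C)(C)C)[C@@H](C)/C(Cl)=C/C=C/C=C(C)/C=C/C=C/C(=O)O[C@@H]1C[C@@H](C(=O)OCC=C)CC[C@@H]1O[Si](C)(C)C(C)(C)C | intermediate
45 | hexakis-TBS ether of the target, free carboxylic acid (name as in step 28) | CC/C=C/[C@H](O[Si](C)(C)C(C)(C)C)[C@H](Cl)[C@H](O[Si](C)(C)C(C)(C)C)C[C@H](O[Si](C)(C)C(C)(C)C)[C@H](O[Si](C)(C)C(C)(C)C)[C@H](O[Si](C)(C)C(C)(C)C)[C@@H](C)/C(Cl)=C/C=C/C=C(C)/C=C/C=C/C(=O)O[C@@H]1C[C@@H](C(=O)O)CC[C@@H]1O[Si](C)(C)C(C)(C)C | intermediate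
46 | CNP0353301.1 (name as in step 29) | CC/C=C/[C@H](O)[C@H](Cl)[C@H](O)C[C@H](O)[C@H](O)[C@H](O)[C@@H](C)/C(Cl)=C/C=C/C=C(C)/C=C/C=C/C(=O)O[C@@H]1C[C@@H](C(=O)O)CC[C@@H]1O | target

**Summary**

Total step count: 29.
Longest linear sequence: 15 steps (11–15, 18–22, 25–29, from aldehyde 20 to the target).

**Steps most likely to fail**

1. Step 27 (key step). The Lewis acid may cleave silyl ethers or ionise the allylic C19–O bond before chloroboration of the hindered alkyne is complete, and reversible haloboration may erode the Z geometry. The fallback installs the chlorine without a Lewis acid and makes the same bond by a Stille coupling. Setting out from 41, bromination of the alkyne C–H (NBS, cat. AgNO3, acetone) would give the 1-bromoalkyne F1. Palladium(II)-catalysed anti-hydrochlorination (Pd(OAc)2 cat., LiCl, AcOH, MeCN, rt; chloride to C11, proton to C10) would then give the (1Z)-1-bromo-2-chloroalkene F2. In parallel, aldehyde 15 would be converted by a chromium(II) stannyl-olefination (Bu3SnCHBr2, CrCl2, LiI, THF/DMF) into the (8E)-tetraenylstannane F3. Stille coupling of F2 with F3 (Pd2(dba)3, AsPh3, NMP, 40 °C) would rejoin the route at 44.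

2. Step 6. The ortho-acid may collapse the other way or the acyl group may migrate to O4, and Tf2O may be consumed at the phosphoryl oxygen. The fallback inverts C4 by oxidation and reduction instead of substitution. Setting out from 9, Dess–Martin oxidation (NaHCO3, CH2Cl2) would give the α-acyloxy ketone F4. Reduction with NaBH4/CeCl3 in MeOH at −78 °C (axial hydride delivery anti to the axial acyloxy group) should give the cis-hydroxy ester and rejoin the route at 12.

3. Step 11. The enamine of a β-alkoxy aldehyde may lose the alkoxide (β-elimination), and the α-chloroaldehyde may racemise before it is trapped. The fallback takes C18 from the chiral pool. D-serine would be diazotised in aqueous HCl (NaNO2, KCl, 0 °C; net retention) to (2R)-2-chloro-3-hydroxypropanoic acid F5 and esterified (MeOH, cat. HCl) to methyl (2R)-2-chloro-3-hydroxypropanoate F6. PMB trichloroacetimidate with cat. CSA would give methyl (2R)-2-chloro-3-(PMB-oxy)propanoate F7, and DIBAL-H in CH2Cl2 at −78 °C would reduce it to the aldehyde, rejoining the route at 21.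

**Further compounds**

F1 | step 27 | (3S,4R,5S,6S,8R,9R,10S,11E)-1-bromo-4,5,6,8,10-pentakis(TBS-oxy)-9-chloro-3-methyltetradec-11-en-1-yne | CC/C=C/[C@H](O[Si](C)(C)C(C)(C)C)[C@H](Cl)[C@H](O[Si](C)(C)C(C)(C)C)C[C@H](O[Si](C)(C)C(C)(C)C)[C@H](O[Si](C)(C)C(C)(C)C)[C@H](O[Si](C)(C)C(C)(C)C)[C@@H](C)C#CBr
F2 | step 27 | (1Z,3R,4R,5S,6S,8R,9R,10S,11E)-1-bromo-2,9-dichloro-4,5,6,8,10-pentakis(TBS-oxy)-3-methyltetradeca-1,11-diene | CC/C=C/[C@H](O[Si](C)(C)C(C)(C)C)[C@H](Cl)[C@H](O[Si](C)(C)C(C)(C)C)C[C@H](O[Si](C)(C)C(C)(C)C)[C@H](O[Si](C)(C)C(C)(C)C)[C@H](O[Si](C)(C)C(C)(C)C)[C@@H](C)/C(Cl)=C/Br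
F3 | step 27 | allyl (1S,3R,4S)-4-(TBS-oxy)-3-{[(2E,4E,6E,8E)-6-methyl-9-(tributylstannyl)nona-2,4,6,8-tetraenoyl]oxy}cyclohexane-1-carboxylate | CCCC[Sn](CCCC)(CCCC)/C=C/C=C(C)/C=C/C=C/C(=O)O[C@@H]1C[C@@H](C(=O)OCC=C)CC[C@@H]1O[Si](C)(C)C(C)(C)C
F4 | step 6 | allyl (1S,3R)-3-{[(2E)-4-(diethoxyphosphoryl)but-2-enoyl]oxy}-4-oxocyclohexane-1-carboxylate | CCOP(=O)(OCC)C/C=C/C(=O)O[C@@H]1C[C@@H](C(=O)OCC=C)CCC1=O
F5 | step 11 | (2R)-2-chloro-3-hydroxypropanoic acid | OC(=O)[C@H](Cl)CO
F6 | step 11 | methyl (2R)-2-chloro-3-hydroxypropanoate | COC(=O)[C@H](Cl)CO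
F7 | step 11 | methyl (2R)-2-chloro-3-[(4-methoxybenzyl)oxy]propanoate | COC(=O)[C@H](Cl)COCc1ccc(OC)cc1
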